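(Readings and results were generated by integration for substances that don't exist; the scatter is artificial.)

Side product divided by target rises early in a run, so compare it at equal conversion: there, per unit of starting material charged, I expect it to hold still. Watch that ratio.

| flask | starting material | remark | time |
|---|---|---|---|
| green | 0.11 M | the very flask that is asked about, followed so far |  |
| violet | 0.17 M | run made earlier |  |
| flask | 0.11 M |  | 8.0 h |

green run (percent of the starting material charged)

| time / min | target / % | side product / % |
|---|---|---|
| 8.00 | 4.0 | 0 |
| 12.0 | 5.1 | 0.1 |
| 20.0 | 9.4 | 0.2 |
| 40.0 | 17.5 | 0.9 |
| 60.0 | 24.2 | 1.5 |
| 90.0 | 34.2 | 1.6 |

violet run (percent of the starting material charged)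

| time / h | target / % | side product / % |
|---|---|---|
| 1.33 | 31.6 | 1.8 |
| 2.50 | 48.1 | 3.6 |
| 4.00 | 62.3 | 4.6 |
| 5.00 | 67.9 | 4.8 |
| 6.00 | 72.0 | 5.3 |
| 8.00 | 76.4 | 5.5 |

(standard deviation of a reading: 0.3 percentage points)

- percent here means starting material units held: one side product counts as two
- a reading or a percentage of target counts all its forms, free or not
- the reaction counts as stopped when no species that holds the starting material changes by six tenths of a point or more over the second half of the time

1. why nothing more happens at 8.0 h, or that something still does (all of the starting material has reacted / it is still moving / forward and back rates have come level)
2. how much target there is at 8.0 h, in percent of the starting material charged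
3. how much side product there is at 8.0 h, in percent of the starting material charged
4. how much intermediate B there is at 8.0 h, in percent of the starting material charged

Target barely notices the charge: green reads 34.2% at 90.0 min, and violet reads 31.6% at 1.33 h. So I take target as first order in starting material. Side product takes two starting units, so I take it as second order. Divide one rate by the other and time drops out: at equal conversion, side product over target scales with the charge.

Violet's last readings, divided by its charge, give 0.423 L mol⁻¹. This is the side-product ratio per unit of charge, a selectivity factor. At the green charge it gives 0.0466 for the same 8.00 h, where I expect the same conversion. Green's readings stop at target 34.2%, so they are no check on it.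

Violet still gains 14 percentage points of target from 4.00 h to 8.00 h, so I say the green flask is still moving. I take violet's 76.4% for its target, which makes side product 3.56%.

The forecast says it is still moving, with target 77.5% (72.5% to 82%), intermediate B 3% (0% to 12%) and side product 3.8% (2.5% to 5.6%), called “roughly second order, since two starting units make one”, which is higher than my figure.

The flask gives: it is still moving, target 76.9%, side product 3.64%, intermediate B 1.89%.

    intermediate A ⇌ intermediate B (K = 2.00, k = 0.0440 min⁻¹)
    crystals ⇌ target, rate k2*(cs2 - [target]) while solid is left; crystals form when [target] > cs2 (solubility = 47.0 mM, k = 0.760 min⁻¹)
    starting material → target (k = 0.00490 min⁻¹)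
    starting material + intermediate A → side product (k = 0.0740 L mol⁻¹ min⁻¹)
    intermediate A → decomposed reagent (k = 0.0170 min⁻¹)
    starting material → intermediate A (k = 0.00100 min⁻¹)

This flask is still moving because its time ends with 5.6% of the starting material left; left ten times as long, conversion goes from 94.4% to 100%. Side product needs starting material and intermediate A together, and intermediate A comes from starting material, so both partners scale with the charge. Target needs starting material by itself. In this flask side product over target comes to 0.0473, against the carried 0.0466. A neighbour flask of the same charge, read at 20 h, holds target 81.4%. The carried ratio turns that into 3.79% of side product, and the neighbour holds 3.71%.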